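**Plan**

- Retrosynthesis: the hemiketal bond O1–C2 is opened to the 1,3-diketo acid, and its C2 carbonyl is held as the enol lactone of the ring B carboxyl (an isocoumarin). Ring A is then cut at C5–C6 and C4a–C8a, and the remaining alkynyl ketone at C4–C4a.
- Enabling feature: ring A carries the acyl carbon C4 on C4a, between heptyl on C5 and oxygen on C8a, with the second oxygen on C7 para to C4a. A 1,1,3-trioxygenated butadiene (C6, C7, C8, C8a) adding to an alkynyl ketone whose triple bond is C5≡C4a gives exactly this pattern.
- Forward: ring B is bought as an arene. The lactone ring of the isocoumarin is closed first (C-acylation of a homophthalic anhydride), the side chain is extended to the ynone by acyl–alkynyl coupling, and ring A is built last by Diels–Alder addition and aromatization. Hydroxide then opens the lactone and the pyranone ring closes as the hemiketal.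
- Stereochemistry: C2 is the only stereocentre and is labile. It is fixed at the very end by crystallization of the quinidine or quinine salt under equilibrating conditions and cold release of the (R)-acid.

Key step: step 10

Remark on the chemistry: C2 epimerizes through ring–chain tautomerism with the achiral 1,3-diketone; it is assumed that the free (R)-acid holds its configuration as a solid and in cold, base-free solution.

**Route**

Step 1
Reactants: 1 methyl acetoacetate
Product: 2 methyl 3-(trimethylsilyloxy)but-2-enoate (E/Z mixture)
Conditions: TMSCl, Et3N, hexane, rt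
Reagents that add atoms: chlorotrimethylsilane, C[Si](C)(C)Cl
Why: Triethylamine and the chlorosilane trap the enol of the β-keto ester as its silyl enol ether (O-silylation), and both double-bond isomers converge in the next step.

Step 2
Reactants: 2 methyl 3-(trimethylsilyloxy)but-2-enoate
Product: 3 (1Z)-1-methoxy-1,3-bis(trimethylsilyloxy)buta-1,3-diene
Conditions: LiN(i-Pr)2 (LDA), THF, −78 °C; TMSCl, −78 → 0 °C; non-aqueous work-up
Reagents that add atoms: chlorotrimethylsilane, C[Si](C)(C)Cl
Why: The amide base removes a γ-proton of the silyloxy crotonate and the ester dienolate is silylated on oxygen (silyl ketene acetal formation), which should give the trioxygenated diene.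

Step 3
Reactants: 4 methyl 2-(3,5-dimethoxyphenyl)acetate
Product: 5 methyl 2-(2-formyl-3,5-dimethoxyphenyl)acetate
Conditions: POCl3, DMF, 0 → 60 °C; ice–water
Reagents that add atoms: N,N-dimethylformamide, CN(C)C=O; water, O
Why: Vilsmeier–Haack formylation should enter at C2, para to one methoxy group and ortho to the other, because the position between the two methoxy groups is the more hindered one.

Step 4
Reactants: 5 methyl 2-(2-formyl-3,5-dimethoxyphenyl)acetate
Product: 7 2-(carboxymethyl)-4,6-dimethoxybenzoic acid, via monoester acid 6 (not isolated)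
Conditions: NaClO2, NaH2PO4, 2-methyl-2-butene, t-BuOH/H2O, rt; then NaOH (aq), 40 °C; HCl to pH 1
Reagents that add atoms: sodium chlorite, [Na+].[O-]Cl=O; sodium hydroxide, [Na+].[OH-]
Why: Pinnick oxidation turns the electron-rich aldehyde into the benzoic acid while the alkene traps hypochlorous acid, and NaOH added to the same flask saponifies the unhindered aliphatic methyl ester to the homophthalic acid.

Step 5
Reactants: 7 2-(carboxymethyl)-4,6-dimethoxybenzoic acid
Product: 8 6,8-dimethoxyisochromane-1,3-dione
Conditions: Ac2O, toluene, 110 °C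
Reagents that add atoms: none
Why: Acetic anhydride dehydrates the diacid to the six-membered cyclic anhydride (anhydride formation), the usual activation of a homophthalic acid.

Step 6
Reactants: 8 6,8-dimethoxyisochromane-1,3-dione; 9 methyl 3-chloro-3-oxopropanoate (methyl malonyl chloride)
Product: 12 methyl 2-(6,8-dimethoxy-1-oxo-1H-isochromen-3-yl)acetate, via C-acylated anhydride 10 (not isolated), via keto acid 11 (not isolated)
Conditions: TMG, Et3N, MeCN, −20 → 0 °C; 2 M HCl, 40 °C; then TsOH·H2O (cat.), toluene, reflux, azeotropic removal of water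
Reagents that add atoms: none
Why: Tetramethylguanidine deprotonates C4 of the anhydride, which is C-acylated by the acid chloride (acylation of a homophthalic anhydride); aqueous acid opens the product to a β-keto acid that loses CO2, and acid-catalysed enol lactonization of the keto acid should close the isocoumarin with the C3=C4 bond in conjugation with the arene.

Step 7
Reactants: 12 methyl 2-(6,8-dimethoxy-1-oxo-1H-isochromen-3-yl)acetate
Product: 13 2-(6,8-dihydroxy-1-oxo-1H-isochromen-3-yl)acetic acid
Conditions: BBr3 (8 equiv), CH2Cl2, −78 °C → rt; H2O, 0 °C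
Reagents that add atoms: none
Why: BBr3 should cleave both aryl methyl ethers and, in excess at room temperature, the unhindered methyl ester by bromide attack at the methyl groups (Lewis acid dealkylation), conditions that 6,8-dimethoxyisocoumarin lactones tolerate.

Step 8
Reactants: 13 2-(6,8-dihydroxy-1-oxo-1H-isochromen-3-yl)acetic acid
Product: 14 tert-butyldimethylsilyl 2-[6,8-bis(tert-butyldimethylsilyloxy)-1-oxo-1H-isochromen-3-yl]acetate
Conditions: TBSCl (3.5 equiv), imidazole, DMF, 40 °C
Reagents that add atoms: tert-butyl(chloro)dimethylsilane, CC(C)(C)[Si](C)(C)Cl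
Why: Silylation covers the two phenols, whose acidity would destroy the diene of step 10, and turns the acid into its silyl ester, the direct precursor of the acid chloride.

Step 9
Reactants: 14 tert-butyldimethylsilyl 2-[6,8-bis(tert-butyldimethylsilyloxy)-1-oxo-1H-isochromen-3-yl]acetate; 15 non-1-yne
Product: 19 6,8-bis(tert-butyldimethylsilyloxy)-3-(2-oxoundec-3-yn-1-yl)-1H-isochromen-1-one, via acid chloride 16 (not isolated), via non-1-ynyllithium 17 (not isolated), via chloro(non-1-ynyl)zinc 18 (not isolated)
Conditions: 14, (COCl)2, DMF (cat.), CH2Cl2, 0 °C → rt, evaporation; separately 15, n-BuLi, THF, −78 °C, then ZnCl2, 0 °C; combined with Pd(PPh3)4 (5 mol %), THF, 0 °C → rt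
Reagents that add atoms: none
Why: Oxalyl chloride with catalytic DMF converts the silyl ester into the acid chloride without releasing HCl, and zerovalent palladium couples it with the alkynylzinc chloride (Negishi acylation), a weakly basic nucleophile that should neither enolize the acid chloride nor attack the lactone.

Step 10
Reactants: 19 6,8-bis(tert-butyldimethylsilyloxy)-3-(2-oxoundec-3-yn-1-yl)-1H-isochromen-1-one; 3 (1Z)-1-methoxy-1,3-bis(trimethylsilyloxy)buta-1,3-diene
Product: 22 6,8-bis(tert-butyldimethylsilyloxy)-3-[2-(2-heptyl-4,6-dihydroxyphenyl)-2-oxoethyl]-1H-isochromen-1-one, via cyclohexadiene cycloadduct 20 (not isolated), via ring A trimethylsilyl ether 21 (not isolated)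
Conditions: 3 (2.5 equiv), toluene, 90 °C, sealed vessel; then MeOH, PPTS (cat.), 0 °C → rt
Reagents that add atoms: none
Why: The electron-rich diene 3 and the electron-poor triple bond of 19 should combine in a thermal, strongly asynchronous [4+2] cycloaddition (Diels–Alder reaction) in which the CH2 terminus of 3 bonds to the heptyl-bearing β-carbon (C5–C6) and the ketene acetal carbon to the α-carbon (C4a–C8a), giving cyclohexa-1,4-diene 20. The mixed ketal carbon of 20 then expels methoxytrimethylsilane and a proton shifts from C6 to oxygen, so that ring A aromatizes to 21 with a free hydroxyl on C8a and a silyl ether on C7, which methanol with a trace of acid converts into 22. The closest known reaction type is the Diels–Alder benzannulation of 1-alkoxy-1,3-bis(silyloxy)buta-1,3-dienes with acetylenic ketones and esters to give 2-acylresorcinols. Ring A, the only ring closed, forms by an intermolecular six-membered [4+2] closure that makes both new bonds in one operation, and no stereocentre results because the single sp3 ketal carbon of 20 is lost on aromatization. The step needs regioselectivity, secured by the match of the largest HOMO coefficient at the diene CH2 with the largest LUMO coefficient at the ynone β-carbon, and chemoselectivity for the ynone over the enol-lactone C3=C4 bond of the isocoumarin, secured by the far lower LUMO of the conjugated alkyne. The lactone holds the future C2 carbonyl as an acylated enol, so no free 1,3-diketone is present that could close onto the alkyne to a γ-pyrone, and the silyl ethers on ring B remove the phenolic protons that would quench the diene.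

Step 11
Reactants: 22 6,8-bis(tert-butyldimethylsilyloxy)-3-[2-(2-heptyl-4,6-dihydroxyphenyl)-2-oxoethyl]-1H-isochromen-1-one
Product: 25 rac-2-[(5-heptyl-2,7-dihydroxy-4-oxo-3,4-dihydro-2H-chromen-2-yl)methyl]-4,6-dihydroxybenzoic acid, via desilylated isocoumarin 23 (not isolated), via open-chain diketo acid 24 (not isolated)
Conditions: KOH (2 M aq, 10 equiv), MeOH/THF, argon, 0 → 40 °C; 1 M HCl to pH 3, 0 °C
Reagents that add atoms: potassium hydroxide, [K+].[OH-]
Why: Hydroxide cleaves the two aryl silyl ethers and saponifies the enol lactone (alkaline hydrolysis of an isocoumarin to its keto acid), the freed 1,3-diketone being shielded from retro-Claisen cleavage as its enolate, and on cold acidification the ring A hydroxyl ortho to the ketone should add to the C2 carbonyl to give the 2-hydroxychroman-4-one, at this stage without control at C2.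

Step 12
Reactants: 25 rac-2-[(5-heptyl-2,7-dihydroxy-4-oxo-3,4-dihydro-2H-chromen-2-yl)methyl]-4,6-dihydroxybenzoic acid
Product: 26 quinidinium or quininium (R)-2-[(5-heptyl-2,7-dihydroxy-4-oxo-3,4-dihydro-2H-chromen-2-yl)methyl]-4,6-dihydroxybenzoate (1:1 salt)
Conditions: quinidine or quinine (1.1 equiv, chosen for the C2 configuration of 26), MeCN/acetone, 45 → 20 °C, slurry aged with stirring; filtration
Reagents that add atoms: quinidine or quinine, COC1=CC2=C(C=CN=C2C=C1)C(C3CC4CCN3CC4C=C)O
Why: Proposed new method: the tertiary amine opens the hemiketal reversibly to the achiral phenoxide/1,3-diketone, so the two diastereomeric ammonium carboxylates interconvert in solution while the less soluble one, that of the (R)-acid with the chosen alkaloid, crystallizes and draws the whole material into one configuration at C2 (a tertiary amine is used because primary and secondary amines would condense with the diketone); the closest known reaction type is the crystallization-induced diastereomer transformation of configurationally labile lactols, hemiaminals and easily enolized acids as salts of chiral amines, which has not been shown on 2-hydroxychroman-4-one hemiketals.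

Step 13
Reactants: 26 quinidinium or quininium (R)-2-[(5-heptyl-2,7-dihydroxy-4-oxo-3,4-dihydro-2H-chromen-2-yl)methyl]-4,6-dihydroxybenzoate
Product: 27 (R)-2-[(5-heptyl-2,7-dihydroxy-4-oxo-3,4-dihydro-2H-chromen-2-yl)methyl]-4,6-dihydroxybenzoic acid (CNP0232458.1)
Conditions: 0.5 M HCl (1.05 equiv), EtOAc, 0 °C; phases separated at once, dried and evaporated cold
Reagents that add atoms: none
Why: Cold dilute acid protonates the carboxylate and carries the alkaloid into the water layer (salt break), and with no base left and the acid kept cold, ring opening at C2 should be too slow to erode the configuration fixed in the crystal.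

**Compound list**

1 | methyl acetoacetate | COC(=O)CC(C)=O | starting material
2 | methyl 3-(trimethylsilyloxy)but-2-enoate (E/Z mixture) | COC(=O)C=C(C)O[Si](C)(C)C | intermediate
3 | (1Z)-1-methoxy-1,3-bis(trimethylsilyloxy)buta-1,3-diene | C=C(O[Si](C)(C)C)/C=C(/OC)O[Si](C)(C)C | intermediate
4 | methyl 2-(3,5-dimethoxyphenyl)acetate | COC(=O)Cc1cc(OC)cc(OC)c1 | starting material
5 | methyl 2-(2-formyl-3,5-dimethoxyphenyl)acetate | COC(=O)Cc1cc(OC)cc(OC)c1C=O | intermediate
6 | 2,4-dimethoxy-6-(2-methoxy-2-oxoethyl)benzoic acid | COC(=O)Cc1cc(OC)cc(OC)c1C(=O)O | intermediate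
7 | 2-(carboxymethyl)-4,6-dimethoxybenzoic acid | COc1cc(CC(=O)O)c(C(=O)O)c(OC)c1 | intermediate
8 | 6,8-dimethoxyisochromane-1,3-dione | COc1cc2CC(=O)OC(=O)c2c(OC)c1 | intermediate
9 | methyl 3-chloro-3-oxopropanoate (methyl malonyl chloride) | COC(=O)CC(=O)Cl | starting material
10 | 6,8-dimethoxy-4-(3-methoxy-3-oxopropanoyl)isochromane-1,3-dione | COC(=O)CC(=O)C1C(=O)OC(=O)c2c(OC)cc(OC)cc21 | intermediate
11 | 2,4-dimethoxy-6-(4-methoxy-2,4-dioxobutyl)benzoic acid | COC(=O)CC(=O)Cc1cc(OC)cc(OC)c1C(=O)O | intermediate
12 | methyl 2-(6,8-dimethoxy-1-oxo-1H-isochromen-3-yl)acetate | COC(=O)Cc1cc2cc(OC)cc(OC)c2c(=O)o1 | intermediate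
13 | 2-(6,8-dihydroxy-1-oxo-1H-isochromen-3-yl)acetic acid | O=C(O)Cc1cc2cc(O)cc(O)c2c(=O)o1 | intermediate
14 | tert-butyldimethylsilyl 2-[6,8-bis(tert-butyldimethylsilyloxy)-1-oxo-1H-isochromen-3-yl]acetate | CC(C)(C)[Si](C)(C)OC(=O)Cc1cc2cc(O[Si](C)(C)C(C)(C)C)cc(O[Si](C)(C)C(C)(C)C)c2c(=O)o1 | intermediate
15 | non-1-yne | CCCCCCCC#C | starting material
16 | 2-[6,8-bis(tert-butyldimethylsilyloxy)-1-oxo-1H-isochromen-3-yl]acetyl chloride | O=C(Cl)Cc1cc2cc(O[Si](C)(C)C(C)(C)C)cc(O[Si](C)(C)C(C)(C)C)c2c(=O)o1 | intermediate
17 | non-1-ynyllithium | [Li]C#CCCCCCCC | intermediate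
18 | chloro(non-1-ynyl)zinc | Cl[Zn]C#CCCCCCCC | intermediate
19 | 6,8-bis(tert-butyldimethylsilyloxy)-3-(2-oxoundec-3-yn-1-yl)-1H-isochromen-1-one | CCCCCCCC#CC(=O)Cc1cc2cc(O[Si](C)(C)C(C)(C)C)cc(O[Si](C)(C)C(C)(C)C)c2c(=O)o1 | intermediate
20 | 6,8-bis(tert-butyldimethylsilyloxy)-3-{2-[2-heptyl-6-methoxy-4,6-bis(trimethylsilyloxy)cyclohexa-1,4-dien-1-yl]-2-oxoethyl}-1H-isochromen-1-one (racemic at the ketal carbon) | CCCCCCCC1=C(C(=O)Cc2cc3cc(O[Si](C)(C)C(C)(C)C)cc(O[Si](C)(C)C(C)(C)C)c3c(=O)o2)C(OC)(O[Si](C)(C)C)C=C(O[Si](C)(C)C)C1 | intermediate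
21 | 6,8-bis(tert-butyldimethylsilyloxy)-3-{2-[2-heptyl-6-hydroxy-4-(trimethylsilyloxy)phenyl]-2-oxoethyl}-1H-isochromen-1-one | CCCCCCCc1cc(O[Si](C)(C)C)cc(O)c1C(=O)Cc1cc2cc(O[Si](C)(C)C(C)(C)C)cc(O[Si](C)(C)C(C)(C)C)c2c(=O)o1 | intermediate
22 | 6,8-bis(tert-butyldimethylsilyloxy)-3-[2-(2-heptyl-4,6-dihydroxyphenyl)-2-oxoethyl]-1H-isochromen-1-one | CCCCCCCc1cc(O)cc(O)c1C(=O)Cc1cc2cc(O[Si](C)(C)C(C)(C)C)cc(O[Si](C)(C)C(C)(C)C)c2c(=O)o1 | intermediate
23 | 3-[2-(2-heptyl-4,6-dihydroxyphenyl)-2-oxoethyl]-6,8-dihydroxy-1H-isochromen-1-one | CCCCCCCc1cc(O)cc(O)c1C(=O)Cc1cc2cc(O)cc(O)c2c(=O)o1 | intermediate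
24 | 2-[4-(2-heptyl-4,6-dihydroxyphenyl)-2,4-dioxobutyl]-4,6-dihydroxybenzoic acid | CCCCCCCc1cc(O)cc(O)c1C(=O)CC(=O)Cc1cc(O)cc(O)c1C(=O)O | intermediate
25 | rac-2-[(5-heptyl-2,7-dihydroxy-4-oxo-3,4-dihydro-2H-chromen-2-yl)methyl]-4,6-dihydroxybenzoic acid | CCCCCCCc1cc(O)cc2c1C(=O)CC(O)(Cc1cc(O)cc(O)c1C(=O)O)O2 | intermediate
26 | quinidinium or quininium (R)-2-[(5-heptyl-2,7-dihydroxy-4-oxo-3,4-dihydro-2H-chromen-2-yl)methyl]-4,6-dihydroxybenzoate (alkaloid stereocentres left unspecified in the SMILES) | CCCCCCCc1cc(O)cc2c1C(=O)C[C@@](O)(Cc1cc(O)cc(O)c1C(=O)[O-])O2.COC1=CC2=C(C=CN=C2C=C1)C(C3CC4CC[NH+]3CC4C=C)O | intermediate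
27 | (R)-2-[(5-heptyl-2,7-dihydroxy-4-oxo-3,4-dihydro-2H-chromen-2-yl)methyl]-4,6-dihydroxybenzoic acid | CCCCCCCc1cc(O)cc2c1C(=O)C[C@@](O)(Cc1cc(O)cc(O)c1C(=O)O)O2 | target

**Count and risks**

Total step count: 13. Longest linear sequence: 11 steps (steps 3 to 13, from 4 to 27); the diene branch (steps 1 and 2) joins at step 10.

Steps most likely to fail:

1. Step 12. The salts may not crystallize, or the exchange between the diastereomers through the open diketone may be slower than crystal growth, so that the solid is not driven to one configuration; the configuration may also erode while the acid is released. Fallback: starting from 25, the racemate is resolved by preparative chromatography on a chiral stationary phase (amylose tris(3,5-dimethylphenylcarbamate), CO2/MeOH with a little formic acid, 5 °C). One fraction is 27 itself, where the route is rejoined. The other is (S)-2-[(5-heptyl-2,7-dihydroxy-4-oxo-3,4-dihydro-2H-chromen-2-yl)methyl]-4,6-dihydroxybenzoic acid F1, which is left to racemize in MeCN containing Et3N (through 24) and is injected again.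

2. Step 10. Silyl transfer from the diene to the enolizable CH2 between ketone and isocoumarin, and thermal decay of the diene, may outrun the cycloaddition. Fallback: starting from 13, ring A is brought in ready-made by Friedel–Crafts acylation of purchased 5-heptylresorcinol (CCCCCCCc1cc(O)cc(O)c1) with the free acid in BF3·OEt2 at 70 °C, the standard way to 2,4-dihydroxyphenyl benzyl ketones. Acylation ortho to the heptyl group gives 23, where the route is rejoined, and the KOH treatment of step 11 carries it on to 25. The price is the positional isomer acylated between the two hydroxyls, which has to be removed by chromatography. This detour makes no compound outside the list (F0).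

3. Step 9. Loss of carbon monoxide from the acylpalladium intermediate, whose CH2 is allyl-like, and ketene formation from the enolizable acid chloride may divert the coupling. Fallback: starting from 14, the acid chloride 16 is made as before and is treated with N,O-dimethylhydroxylamine hydrochloride and pyridine in CH2Cl2 at 0 °C to give 2-[6,8-bis(tert-butyldimethylsilyloxy)-1-oxo-1H-isochromen-3-yl]-N-methoxy-N-methylacetamide F2. Addition of non-1-ynyllithium 17 in THF at −78 °C (Weinreb ketone synthesis) and cold acidic quench of the stable chelate then give 19, where the route is rejoined, without palladium and without contact between an acid chloride and an organometallic.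

**Further compounds**

F1 | step 12 | (S)-2-[(5-heptyl-2,7-dihydroxy-4-oxo-3,4-dihydro-2H-chromen-2-yl)methyl]-4,6-dihydroxybenzoic acid | CCCCCCCc1cc(O)cc2c1C(=O)C[C@](O)(Cc1cc(O)cc(O)c1C(=O)O)O2
F0 | step 10 | none | none
F2 | step 9 | 2-[6,8-bis(tert-butyldimethylsilyloxy)-1-oxo-1H-isochromen-3-yl]-N-methoxy-N-methylacetamide | CON(C)C(=O)Cc1cc2cc(O[Si](C)(C)C(C)(C)C)cc(O[Si](C)(C)C(C)(C)C)c2c(=O)o1
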